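## Retrosynthetic overview

1. 35 ⇐ 34 ⇐ 32: the pyrandione ring (O1', C2'–C6') is closed last. A Wolff 1,2-shift moves C8 from C2' to C3' in a 2-diazo-1,3-diketone, and O1' captures the acylketene carbon C2'.
2. 32 ⇐ 23 + 27: the C2'–C3' bond comes from acylation of a methyl ketone enolate (made from ethyl (S)-3-hydroxybutanoate) by the β-lactone carbonyl, the future C2'.
3. 23 ⇐ 20 (key): O7 on C7 and the carbon substituent on C8 are vicinal and cis on the carbocycle C4a–C5–C6–C7–C8–C8a, so a four-membered ring O7–C2'(=O)–C8–C7 can bridge them. An isothiourea-bound enolate of the C8a acetic acid arm forms C7–C8 (carbocycle) and O7–C2' (β-lactone) in one operation.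
4. 20 ⇐ 14 + 16: pyruvoylation of the 4-methylene anhydrobase of a 4-methylpyrylium salt, then chlorination at C5. 14 ⇐ 12 (methyl addition to the 4-pyranone) ⇐ kojic acid 1, enal 7 (from (S)-2-methylbutan-1-ol) and a Reformatsky zinc reagent.
5. Ring order: pyran ring (from kojic acid) → carbocycle and β-lactone together (step 15) → β-lactone opened → pyrandione ring (step 23).

Key step: step 15

Remarks on the chemistry:
- Locants: isochromene numbering O2, C1–C8a for the bicyclic core and O1', C2'–C6' for the pyrandione; "dienyl" means (1E,3E,5S)-3,5-dimethylhepta-1,3-dien-1-yl.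
- Assumption: C3' lies between two carbonyl groups and epimerises through the enol, so its (R) configuration is taken to be the thermodynamically preferred one and is not set by a dedicated step.
- Assumption: the exocyclic C4a=C5 bond of the push–pull pyranylidenes 18–22 rotates easily; the SMILES show the isomer with C6 cis to C8a, which is the one that cyclises.

## Route

Step 1
Reactants: 1 kojic acid
Product: 2 2-(hydroxymethyl)-5-[(4-methoxybenzyl)oxy]-4H-pyran-4-one
Conditions: PMBCl, K2CO3, DMF, 70 °C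
Reagents that add atoms: 4-methoxybenzyl chloride, COc1ccc(CCl)cc1
Why: Williamson ether synthesis in which carbonate deprotonates only the acidic enolic 5-OH, so that the primary alcohol stays free.

Step 2
Reactants: 2 2-(hydroxymethyl)-5-[(4-methoxybenzyl)oxy]-4H-pyran-4-one
Product: 3 2-(bromomethyl)-5-[(4-methoxybenzyl)oxy]-4H-pyran-4-one
Conditions: CBr4, PPh3, CH2Cl2, 0 °C
Reagents that add atoms: carbon tetrabromide, BrC(Br)(Br)Br
Why: Appel bromination converts the primary alcohol under neutral conditions that leave the acid-labile PMB ether untouched.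

Step 3
Reactants: 3 2-(bromomethyl)-5-[(4-methoxybenzyl)oxy]-4H-pyran-4-one
Product: 4 diethyl {5-[(4-methoxybenzyl)oxy]-4-oxo-4H-pyran-2-yl}methylphosphonate
Conditions: P(OEt)3, toluene, 110 °C
Reagents that add atoms: triethyl phosphite, CCOP(OCC)OCC
Why: Michaelis–Arbuzov reaction of an activated primary bromide, driven by loss of bromoethane.

Step 4
Reactants: 5 (S)-2-methylbutan-1-ol
Product: 6 (S)-2-methylbutanal
Conditions: TEMPO (catalytic), PhI(OAc)2, CH2Cl2, 20 °C; washed solution carried on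
Reagents that add atoms: none
Why: Oxoammonium (TEMPO) oxidation stops at the aldehyde and runs without base, so the α-stereocentre should not be enolised.

Step 5
Reactants: 6 (S)-2-methylbutanal
Product: 7 (2E,4S)-2,4-dimethylhex-2-enal
Conditions: Ph3P=C(CH3)CHO, toluene, 80 °C
Reagents that add atoms: 2-(triphenylphosphoranylidene)propanal, CC(C=O)=P(c1ccccc1)(c1ccccc1)c1ccccc1
Why: Wittig olefination with a formyl-stabilised ylide gives the (E)-trisubstituted enal under thermodynamic control, and the neutral ylide should not epimerise the α-branched aldehyde.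

Step 6
Reactants: 4 diethyl {5-[(4-methoxybenzyl)oxy]-4-oxo-4H-pyran-2-yl}methylphosphonate; 7 (2E,4S)-2,4-dimethylhex-2-enal
Product: 9 2-[(1E,3E,5S)-3,5-dimethylhepta-1,3-dien-1-yl]-5-[(4-methoxybenzyl)oxy]-4H-pyran-4-one, via lithiated phosphonate 8 (not isolated)
Conditions: LiN(SiMe3)2, THF, −78 °C; then 7, −78 → 0 °C
Reagents that add atoms: none
Why: Horner–Wadsworth–Emmons olefination of the vinylogously stabilised phosphonate anion with the enal gives the new disubstituted alkene as the (E) isomer, and carbonyl addition is much faster than γ-deprotonation of 7, so the allylic stereocentre is kept.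

Step 7
Reactants: 9 2-[(1E,3E,5S)-3,5-dimethylhepta-1,3-dien-1-yl]-5-[(4-methoxybenzyl)oxy]-4H-pyran-4-one
Product: 10 2-[(1E,3E,5S)-3,5-dimethylhepta-1,3-dien-1-yl]-5-hydroxy-4H-pyran-4-one
Conditions: TFA, anisole, CH2Cl2, 0 °C
Reagents that add atoms: none
Why: Acidolysis of the PMB ether is fast because the acidic pyranone enol is a good leaving group, and anisole captures the 4-methoxybenzyl cation by Friedel–Crafts alkylation before it can attack the diene.

Step 8
Reactants: 10 2-[(1E,3E,5S)-3,5-dimethylhepta-1,3-dien-1-yl]-5-hydroxy-4H-pyran-4-one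
Product: 11 6-[(1E,3E,5S)-3,5-dimethylhepta-1,3-dien-1-yl]-4-oxo-4H-pyran-3-yl trifluoromethanesulfonate
Conditions: PhNTf2, Et3N, CH2Cl2, 20 °C
Reagents that add atoms: N-phenylbis(trifluoromethanesulfonimide), O=S(=O)(N(c1ccccc1)S(=O)(=O)C(F)(F)F)C(F)(F)F
Why: O-sulfonylation of the pyranone enolate with a mild triflyl donor gives the enol triflate needed for cross-coupling.

Step 9
Reactants: 11 6-[(1E,3E,5S)-3,5-dimethylhepta-1,3-dien-1-yl]-4-oxo-4H-pyran-3-yl trifluoromethanesulfonate
Product: 12 tert-butyl 2-{6-[(1E,3E,5S)-3,5-dimethylhepta-1,3-dien-1-yl]-4-oxo-4H-pyran-3-yl}acetate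
Conditions: BrZnCH2CO2tBu, Pd2(dba)3 (catalytic), XPhos (catalytic), THF, 50 °C
Reagents that add atoms: (2-tert-butoxy-2-oxoethyl)zinc bromide, CC(C)(C)OC(=O)C[Zn]Br
Why: Negishi coupling of a Reformatsky reagent with the enol triflate (oxidative addition of zerovalent palladium, transmetalation of the zinc enolate, C–C reductive elimination) places the acetate carbon C8 on C8a and leaves the diene alone.

Step 10
Reactants: 12 tert-butyl 2-{6-[(1E,3E,5S)-3,5-dimethylhepta-1,3-dien-1-yl]-4-oxo-4H-pyran-3-yl}acetate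
Product: 14 5-(2-tert-butoxy-2-oxoethyl)-2-[(1E,3E,5S)-3,5-dimethylhepta-1,3-dien-1-yl]-4-methylpyrylium tetrafluoroborate, via pyranol 13 (not isolated)
Conditions: MeLi, CeCl3, THF, −78 °C; then HBF4·OEt2, −78 → 0 °C; Et2O precipitation
Reagents that add atoms: methyllithium, [Li]C; tetrafluoroboric acid (supplies the counter-ion), [H+].F[B-](F)(F)F
Why: The weakly basic organocerium reagent adds 1,2 to the vinylogous ester carbonyl without enolising the ester arm or attacking the tert-butyl ester, and protonation of the doubly allylic tertiary carbinol expels water to give the aromatic pyrylium cation, the classical pyranone-to-pyrylium conversion.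

Step 11
Reactants: 15 pyruvic acid
Product: 16 pyruvoyl chloride
Conditions: Cl2CHOCH3, neat, 50 °C; distillation
Reagents that add atoms: dichloromethyl methyl ether, COC(Cl)Cl
Why: The α,α-dichloro ether converts the α-keto acid into its acid chloride with loss of methyl formate and HCl, the standard preparation of this acyl chloride.

Step 12
Reactants: 14 5-(2-tert-butoxy-2-oxoethyl)-2-[(1E,3E,5S)-3,5-dimethylhepta-1,3-dien-1-yl]-4-methylpyrylium tetrafluoroborate; 16 pyruvoyl chloride
Product: 18 tert-butyl 2-{6-[(1E,3E,5S)-3,5-dimethylhepta-1,3-dien-1-yl]-4-(2,3-dioxobutylidene)-4H-pyran-3-yl}acetate, via anhydrobase 17 (not isolated)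
Conditions: iPr2NEt (2.2 equiv, slow addition), CH2Cl2, −78 → −20 °C
Reagents that add atoms: none
Why: iPr2NEt removes a proton from the acidic 4-methyl group to give the 4-methylene-4H-pyran 17, whose exocyclic carbon (the future C5) is C-acylated by the acid chloride as in known acylations of pyrylium anhydrobases, and loss of a second proton gives the neutral push–pull pyranylidene diketone; slow addition of the hindered base at low temperature should keep deprotonation at the 4-methyl group ahead of the remote tertiary C–H of the dienyl chain.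

Step 13
Reactants: 18 tert-butyl 2-{6-[(1E,3E,5S)-3,5-dimethylhepta-1,3-dien-1-yl]-4-(2,3-dioxobutylidene)-4H-pyran-3-yl}acetate
Product: 19 tert-butyl 2-{4-(1-chloro-2,3-dioxobutylidene)-6-[(1E,3E,5S)-3,5-dimethylhepta-1,3-dien-1-yl]-4H-pyran-3-yl}acetate
Conditions: NCS, CH2Cl2, 0 °C
Reagents that add atoms: N-chlorosuccinimide, ClN1C(=O)CCC1=O
Why: Electrophilic chlorination at C5, the enolate-like carbon of the push–pull system whose attack generates an aromatic pyrylium that then loses H+, in line with the C5 chlorination of azaphilone cores by NCS.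

Step 14
Reactants: 19 tert-butyl 2-{4-(1-chloro-2,3-dioxobutylidene)-6-[(1E,3E,5S)-3,5-dimethylhepta-1,3-dien-1-yl]-4H-pyran-3-yl}acetate
Product: 20 2-{4-(1-chloro-2,3-dioxobutylidene)-6-[(1E,3E,5S)-3,5-dimethylhepta-1,3-dien-1-yl]-4H-pyran-3-yl}acetic acid
Conditions: TFA, CH2Cl2, 0 → 20 °C; toluene azeotrope
Reagents that add atoms: none
Why: Acidolysis of the tert-butyl ester (loss of 2-methylpropene) frees the acid, while the chromophore is only protonated reversibly on the C6 oxygen.

Step 15
Reactants: 20 2-{4-(1-chloro-2,3-dioxobutylidene)-6-[(1E,3E,5S)-3,5-dimethylhepta-1,3-dien-1-yl]-4H-pyran-3-yl}acetic acid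
Product: 23 tricyclic β-lactone of (7S,8S)-5-chloro-3-[(1E,3E,5S)-3,5-dimethylhepta-1,3-dien-1-yl]-7-hydroxy-7-methyl-6-oxo-7,8-dihydro-6H-isochromene-8-carboxylic acid (O7 acylated by the C8 carboxyl), via mixed tosyl anhydride 21 (not isolated), via ammonium enolate 22 (not isolated)
Conditions: TsCl, (S)-HBTM (20 mol %), LiCl, iPr2NEt, CH2Cl2, 20 °C
Reagents that add atoms: none
Why: TsCl turns the acid into mixed anhydride 21, which acylates the isothiourea; deprotonation at C8 gives the (Z)-ammonium enolate 22, whose carbon C8 adds to the C7 ketone, and the C7 alkoxide then attacks the acylammonium carbon and releases the catalyst. This is the nucleophile-catalysed aldol-lactonisation of keto acids to carbocycle-fused β-lactones. The carbocycle C4a–C5–C6–C7–C8–C8a closes by a 6-exo-trig aldol (enolate double bond exocyclic) and the β-lactone O7–C(=O)–C8–C7 by a 4-exo-trig acyl substitution. C8 is set by the catalyst: the enolate oxygen is held syn to sulfur and the phenyl group on C2 of (S)-HBTM shields one face, so C7 bonds to the open face, which is expected to give (8S); C7 follows because a four-membered ring can only be cis-fused to the six-membered ring, which gives (7S). The step needs C7 over C6 selectivity, secured because C6 is a vinylogous ester carbonyl conjugated to O2 (and attack there would close a five-membered ring), and it needs C6 cis to C8a, which the low rotation barrier of the push–pull C4a=C5 bond supplies by equilibration.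

Step 16
Reactants: 24 ethyl (S)-3-hydroxybutanoate
Product: 25 ethyl (S)-3-(triethylsilyloxy)butanoate
Conditions: Et3SiCl, imidazole, CH2Cl2, 0 → 20 °C
Reagents that add atoms: chlorotriethylsilane, CC[Si](Cl)(CC)CC
Why: Standard silylation of a secondary alcohol; the TES ether is stable to the enolate chemistry ahead and can later be removed in the presence of a tertiary TBS ether.

Step 17
Reactants: 25 ethyl (S)-3-(triethylsilyloxy)butanoate
Product: 26 (S)-N-methoxy-N-methyl-3-(triethylsilyloxy)butanamide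
Conditions: MeNH(OMe)·HCl, iPrMgCl, THF, −20 °C
Reagents that add atoms: N,O-dimethylhydroxylamine hydrochloride, CNOC.Cl
Why: Aminolysis of the ester by the chloromagnesium amide gives the Weinreb amide directly, and the β-silyloxy group is not eliminated at this temperature.

Step 18
Reactants: 26 (S)-N-methoxy-N-methyl-3-(triethylsilyloxy)butanamide
Product: 27 (S)-4-(triethylsilyloxy)pentan-2-one
Conditions: MeMgBr, THF, 0 °C; aqueous NH4Cl
Reagents that add atoms: methylmagnesium bromide, C[Mg]Br
Why: Weinreb ketone synthesis, in which the chelated tetrahedral intermediate prevents over-addition.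

Step 19
Reactants: 23 tricyclic β-lactone; 27 (S)-4-(triethylsilyloxy)pentan-2-one
Product: 29 (7S,8S)-5-chloro-3-[(1E,3E,5S)-3,5-dimethylhepta-1,3-dien-1-yl]-7-hydroxy-7-methyl-8-[(5S)-3-oxo-5-(triethylsilyloxy)hexanoyl]-7,8-dihydro-6H-isochromen-6-one, via lithium enolate 28 (not isolated)
Conditions: 27 (2.5 equiv), LiN(iPr)2, THF, −78 °C; then 23, −78 °C; AcOH quench
Reagents that add atoms: none
Why: Claisen-type acylation in which the kinetic methyl-side enolate attacks the strained acyl carbon of the β-lactone (acyl C–O cleavage) and frees the C7 alkoxide; the excess enolate at once converts the product into its diketonate, which should protect C8 from epimerisation and the β-alkoxide from retro-aldol cleavage, and no stereocentre is touched.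

Step 20
Reactants: 29 hydroxy 1,3-diketone
Product: 30 (7S,8S)-5-chloro-8-[(5S)-2-diazo-3-oxo-5-(triethylsilyloxy)hexanoyl]-3-[(1E,3E,5S)-3,5-dimethylhepta-1,3-dien-1-yl]-7-hydroxy-7-methyl-7,8-dihydro-6H-isochromen-6-one
Conditions: 4-acetamidobenzenesulfonyl azide, Et3N, MeCN, 0 → 20 °C
Reagents that add atoms: 4-acetamidobenzenesulfonyl azide, CC(=O)Nc1ccc(cc1)S(=O)(=O)N=[N+]=[N-]
Why: Regitz diazo transfer to the activated methylene of the 1,3-diketone under mild amine base.

Step 21
Reactants: 30 diazo diketone with free C7 hydroxyl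
Product: 31 the O7 tert-butyldimethylsilyl ether of 30
Conditions: tBuMe2SiOTf, 2,6-lutidine, CH2Cl2, −78 → 0 °C
Reagents that add atoms: tert-butyldimethylsilyl trifluoromethanesulfonate, CC(C)(C)[Si](C)(C)OS(=O)(=O)C(F)(F)F
Why: Silyl triflate silylation of the hindered tertiary alcohol, to which the acceptor-substituted diazo group and the TES ether are inert; masking O7 removes the competing capture of the later ketene to a five-membered lactone.

Step 22
Reactants: 31 bis-silyl diazo diketone
Product: 32 (7S,8S)-7-(tert-butyldimethylsilyloxy)-5-chloro-8-[(5S)-2-diazo-5-hydroxy-3-oxohexanoyl]-3-[(1E,3E,5S)-3,5-dimethylhepta-1,3-dien-1-yl]-7-methyl-7,8-dihydro-6H-isochromen-6-one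
Conditions: HF·pyridine, pyridine, THF, 0 °C
Reagents that add atoms: none
Why: Buffered fluoride cleaves the secondary triethylsilyl ether far faster than the hindered tertiary TBS ether, the usual steric differentiation of silyl ethers.

Step 23
Reactants: 32 δ-hydroxy diazo diketone
Product: 34 (7S,8S)-7-(tert-butyldimethylsilyloxy)-5-chloro-3-[(1E,3E,5S)-3,5-dimethylhepta-1,3-dien-1-yl]-7-methyl-8-[(3R,6S)-6-methyl-2,4-dioxooxan-3-yl]-7,8-dihydro-6H-isochromen-6-one, via acylketene 33 (not isolated)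
Conditions: toluene (high dilution), 110 °C
Reagents that add atoms: none
Why: Thermal Wolff rearrangement in which loss of N2 and 1,2-shift of C8 from C2' to C3' (with retention at C8) gives acylketene 33, whose carbon C2' is captured by the C6' hydroxyl to close the six-membered lactone as in the known cyclisation of δ-hydroxy acylketenes to dihydropyran-2,4-diones; the secondary, allylic C8 is expected to migrate in preference to the primary C5' methylene, and C3' equilibrates through the enol.

Step 24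
Reactants: 34 O7-silylated target
Product: 35 target, (7S,8S)-5-chloro-3-[(1E,3E,5S)-3,5-dimethylhepta-1,3-dien-1-yl]-7-hydroxy-7-methyl-8-[(3R,6S)-6-methyl-2,4-dioxooxan-3-yl]-7,8-dihydro-6H-isochromen-6-one
Conditions: HF (48 % aqueous), MeCN, 0 → 20 °C
Reagents that add atoms: none
Why: Acidic fluoride desilylation of the tertiary silyl ether under conditions that the acidic β-keto lactone and the chromophore should tolerate; no base is present, so C8 and the lactone are not disturbed.

## Compound list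

1 | kojic acid | OCC1=CC(=O)C(O)=CO1 | starting material
2 | 2-(hydroxymethyl)-5-[(4-methoxybenzyl)oxy]-4H-pyran-4-one | OCC1=CC(=O)C(OCc2ccc(OC)cc2)=CO1 | intermediate
3 | 2-(bromomethyl)-5-[(4-methoxybenzyl)oxy]-4H-pyran-4-one | BrCC1=CC(=O)C(OCc2ccc(OC)cc2)=CO1 | intermediate
4 | diethyl {5-[(4-methoxybenzyl)oxy]-4-oxo-4H-pyran-2-yl}methylphosphonate | CCOP(=O)(OCC)CC1=CC(=O)C(OCc2ccc(OC)cc2)=CO1 | intermediate
5 | (S)-2-methylbutan-1-ol | CC[C@H](C)CO | starting material
6 | (S)-2-methylbutanal | CC[C@H](C)C=O | intermediate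
7 | (2E,4S)-2,4-dimethylhex-2-enal | CC[C@H](C)/C=C(\C)C=O | intermediate
8 | lithiated phosphonate (α-lithio derivative of 4) | [Li+].CCOP(=O)(OCC)[CH-]C1=CC(=O)C(OCc2ccc(OC)cc2)=CO1 | intermediate (not isolated)
9 | 2-[(1E,3E,5S)-3,5-dimethylhepta-1,3-dien-1-yl]-5-[(4-methoxybenzyl)oxy]-4H-pyran-4-one | CC[C@H](C)/C=C(C)/C=C/C1=CC(=O)C(OCc2ccc(OC)cc2)=CO1 | intermediate
10 | 2-[(1E,3E,5S)-3,5-dimethylhepta-1,3-dien-1-yl]-5-hydroxy-4H-pyran-4-one | CC[C@H](C)/C=C(C)/C=C/C1=CC(=O)C(O)=CO1 | intermediate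
11 | 6-[(1E,3E,5S)-3,5-dimethylhepta-1,3-dien-1-yl]-4-oxo-4H-pyran-3-yl trifluoromethanesulfonate | CC[C@H](C)/C=C(C)/C=C/C1=CC(=O)C(OS(=O)(=O)C(F)(F)F)=CO1 | intermediate
12 | tert-butyl 2-{6-[(1E,3E,5S)-3,5-dimethylhepta-1,3-dien-1-yl]-4-oxo-4H-pyran-3-yl}acetate | CC[C@H](C)/C=C(C)/C=C/C1=CC(=O)C(CC(=O)OC(C)(C)C)=CO1 | intermediate
13 | tert-butyl 2-{6-[dienyl]-4-hydroxy-4-methyl-4H-pyran-3-yl}acetate (both C4 epimers; the centre is lost on ionisation) | CC[C@H](C)/C=C(C)/C=C/C1=CC(C)(O)C(CC(=O)OC(C)(C)C)=CO1 | intermediate (not isolated)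
14 | 5-(2-tert-butoxy-2-oxoethyl)-2-[(1E,3E,5S)-3,5-dimethylhepta-1,3-dien-1-yl]-4-methylpyrylium tetrafluoroborate | CC[C@H](C)/C=C(C)/C=C/c1cc(C)c(CC(=O)OC(C)(C)C)c[o+]1.F[B-](F)(F)F | intermediate
15 | pyruvic acid | CC(=O)C(O)=O | starting material
16 | pyruvoyl chloride | CC(=O)C(Cl)=O | intermediate
17 | anhydrobase, tert-butyl 2-{6-[dienyl]-4-methylidene-4H-pyran-3-yl}acetate | CC[C@H](C)/C=C(C)/C=C/C1=CC(=C)C(CC(=O)OC(C)(C)C)=CO1 | intermediate (not isolated)
18 | tert-butyl 2-{6-[dienyl]-4-(2,3-dioxobutylidene)-4H-pyran-3-yl}acetate | CC[C@H](C)/C=C(C)/C=C/C1=C/C(=C/C(=O)C(C)=O)C(CC(=O)OC(C)(C)C)=CO1 | intermediate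
19 | tert-butyl 2-{4-(1-chloro-2,3-dioxobutylidene)-6-[dienyl]-4H-pyran-3-yl}acetate | CC[C@H](C)/C=C(C)/C=C/C1=C/C(=C(\Cl)C(=O)C(C)=O)C(CC(=O)OC(C)(C)C)=CO1 | intermediate
20 | 2-{4-(1-chloro-2,3-dioxobutylidene)-6-[dienyl]-4H-pyran-3-yl}acetic acid (key-step precursor) | CC[C@H](C)/C=C(C)/C=C/C1=C/C(=C(\Cl)C(=O)C(C)=O)C(CC(=O)O)=CO1 | intermediate
21 | mixed carboxylic 4-toluenesulfonic anhydride of 20 | CC[C@H](C)/C=C(C)/C=C/C1=C/C(=C(\Cl)C(=O)C(C)=O)C(CC(=O)OS(=O)(=O)c2ccc(C)cc2)=CO1 | intermediate (not isolated)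
22 | (Z)-ammonium enolate of the N-acyl (S)-HBTM adduct of 20 (C8=C(O−)–N+) | CC[C@H](C)/C=C(C)/C=C/C1=C/C(=C(\Cl)C(=O)C(C)=O)C(/C=C(\[O-])[N+]2=C3Sc4ccccc4N3CC[C@H]2c2ccccc2)=CO1 | intermediate (not isolated)
23 | tricyclic cis-fused β-lactone, (7S,8S) (key-step product) | CC[C@H](C)/C=C(C)/C=C/C1=CC2=C(Cl)C(=O)[C@@]3(C)OC(=O)[C@H]3C2=CO1 | intermediate
24 | ethyl (S)-3-hydroxybutanoate | C[C@H](O)CC(=O)OCC | starting material
25 | ethyl (S)-3-(triethylsilyloxy)butanoate | CCOC(=O)C[C@H](C)O[Si](CC)(CC)CC | intermediate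
26 | (S)-N-methoxy-N-methyl-3-(triethylsilyloxy)butanamide | CON(C)C(=O)C[C@H](C)O[Si](CC)(CC)CC | intermediate
27 | (S)-4-(triethylsilyloxy)pentan-2-one | CC(=O)C[C@H](C)O[Si](CC)(CC)CC | intermediate
28 | lithium (S)-4-(triethylsilyloxy)pent-1-en-2-olate | [Li]OC(=C)C[C@H](C)O[Si](CC)(CC)CC | intermediate (not isolated)
29 | (7S,8S)-5-chloro-3-[dienyl]-7-hydroxy-7-methyl-8-[(5S)-3-oxo-5-(triethylsilyloxy)hexanoyl]-7,8-dihydro-6H-isochromen-6-one | CC[C@H](C)/C=C(C)/C=C/C1=CC2=C(Cl)C(=O)[C@@](C)(O)[C@@H](C(=O)CC(=O)C[C@H](C)O[Si](CC)(CC)CC)C2=CO1 | intermediate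
30 | 2-diazo derivative of 29 (diazo carbon between the two ketones) | CC[C@H](C)/C=C(C)/C=C/C1=CC2=C(Cl)C(=O)[C@@](C)(O)[C@@H](C(=O)C(=[N+]=[N-])C(=O)C[C@H](C)O[Si](CC)(CC)CC)C2=CO1 | intermediate
31 | O7 tert-butyldimethylsilyl ether of 30 | CC[C@H](C)/C=C(C)/C=C/C1=CC2=C(Cl)C(=O)[C@@](C)(O[Si](C)(C)C(C)(C)C)[C@@H](C(=O)C(=[N+]=[N-])C(=O)C[C@H](C)O[Si](CC)(CC)CC)C2=CO1 | intermediate
32 | (7S,8S)-7-(tert-butyldimethylsilyloxy)-5-chloro-8-[(5S)-2-diazo-5-hydroxy-3-oxohexanoyl]-3-[dienyl]-7-methyl-7,8-dihydro-6H-isochromen-6-one | CC[C@H](C)/C=C(C)/C=C/C1=CC2=C(Cl)C(=O)[C@@](C)(O[Si](C)(C)C(C)(C)C)[C@@H](C(=O)C(=[N+]=[N-])C(=O)C[C@H](C)O)C2=CO1 | intermediate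
33 | acylketene (C8 on C3', ketene carbon C2', free C6' hydroxyl) | CC[C@H](C)/C=C(C)/C=C/C1=CC2=C(Cl)C(=O)[C@@](C)(O[Si](C)(C)C(C)(C)C)[C@@H](C(=C=O)C(=O)C[C@H](C)O)C2=CO1 | intermediate (not isolated)
34 | O7 tert-butyldimethylsilyl ether of the target | CC[C@H](C)/C=C(C)/C=C/C1=CC2=C(Cl)C(=O)[C@@](C)(O[Si](C)(C)C(C)(C)C)[C@@H]([C@@H]3C(=O)C[C@H](C)OC3=O)C2=CO1 | intermediate
35 | (7S,8S)-5-chloro-3-[(1E,3E,5S)-3,5-dimethylhepta-1,3-dien-1-yl]-7-hydroxy-7-methyl-8-[(3R,6S)-6-methyl-2,4-dioxooxan-3-yl]-7,8-dihydro-6H-isochromen-6-one | CC[C@H](C)/C=C(C)/C=C/C1=CC2=C(Cl)C(=O)[C@@](C)(O)[C@@H]([C@@H]3C(=O)C[C@H](C)OC3=O)C2=CO1 | target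

## Step count and risks

Total step count: 24.
Longest linear sequence: 18 steps from kojic acid (steps 1–3, 6–10, 12–15, 19–24).

Steps most likely to fail:

**Step 15 (key step).** The activated acid may be captured by a second molecule (ketene dimerisation or intermolecular acylation) faster than the enolate reaches the crowded, conjugated C7 ketone. Facial discrimination on the catalyst-bound enolate may also be weak, or opposite to the model used to choose the (S) catalyst. A fallback that separates the two bond formations sets out from 20. Thioesterification (PhSH, EDC·HCl, DMAP, CH2Cl2) would give the S-phenyl thioester F1. LiN(SiMe3)2 in THF at −78 → 0 °C would form the thioester enolate, which adds to the C7 ketone, and the aldolate expels thiophenolate to close the β-lactone (thioester aldol-lactonisation). This comes back to the route at 23. The sequence has no catalyst control, so 23 would have to be separated by preparative HPLC from its (7R,8R) diastereomer F2, which forms alongside.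

**Step 23.** During nitrogen loss the C5' methylene may migrate in place of C8, which after capture would give a five-membered lactone; intermolecular capture of the ketene is a further loss. A fallback in which only C8 can migrate sets out from 23:
- LiOH in THF/H2O at 0 °C would open the β-lactone to the hydroxy acid F3.
- tBuMe2SiOTf and 2,6-lutidine would give the bis-silyl compound F4, and K2CO3 in aqueous MeOH would hydrolyse its silyl ester to the O7-silylated acid F5.
- iBuOCOCl and N-methylmorpholine would give the mixed carbonic anhydride F6, which CH2N2 converts into the diazomethyl ketone F7.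
- Wolff rearrangement (AgO2CPh, Et3N, THF) in the presence of ethyl (S)-3-hydroxybutanoate 24 (Arndt–Eistert homologation) would give the homologated ester F8.
- Dieckmann cyclisation (LiN(SiMe3)2, THF, −78 °C) of the C3' enolate onto the ethyl ester would close C3'–C4' and come back to the route at 34.

**Step 12.** The α-keto acid chloride may decompose under the amine, the exocyclic carbon may be acylated twice, and configuration may erode through deprotonation at the dienyl terminus during a slow acylation. A fallback that brings in C6–C7 at the acyloin oxidation level sets out from 14. Acylation of the anhydrobase with the more robust (S)-2-acetoxypropanoyl chloride (iPr2NEt, CH2Cl2, −78 °C) would give the acetoxy ketone F9. Methanolysis (K2CO3, MeOH, 0 °C) would give the α-hydroxy ketone F10. Dess–Martin periodinane (CH2Cl2, 20 °C) would oxidise it to the 1,2-diketone and come back to the route at 18.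

## Further compounds

F1 | step 15 | S-phenyl 2-{4-(1-chloro-2,3-dioxobutylidene)-6-[dienyl]-4H-pyran-3-yl}ethanethioate | CC[C@H](C)/C=C(C)/C=C/C1=C/C(=C(\Cl)C(=O)C(C)=O)C(CC(=O)Sc2ccccc2)=CO1
F2 | step 15 | (7R,8R) diastereomer of β-lactone 23 | CC[C@H](C)/C=C(C)/C=C/C1=CC2=C(Cl)C(=O)[C@]3(C)OC(=O)[C@@H]3C2=CO1
F3 | step 23 | (7S,8S)-5-chloro-3-[dienyl]-7-hydroxy-7-methyl-6-oxo-7,8-dihydro-6H-isochromene-8-carboxylic acid | CC[C@H](C)/C=C(C)/C=C/C1=CC2=C(Cl)C(=O)[C@@](C)(O)[C@@H](C(O)=O)C2=CO1
F4 | step 23 | tert-butyldimethylsilyl ester of the O7 tert-butyldimethylsilyl ether of F3 | CC[C@H](C)/C=C(C)/C=C/C1=CC2=C(Cl)C(=O)[C@@](C)(O[Si](C)(C)C(C)(C)C)[C@@H](C(=O)O[Si](C)(C)C(C)(C)C)C2=CO1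
F5 | step 23 | O7 tert-butyldimethylsilyl ether of acid F3 | CC[C@H](C)/C=C(C)/C=C/C1=CC2=C(Cl)C(=O)[C@@](C)(O[Si](C)(C)C(C)(C)C)[C@@H](C(O)=O)C2=CO1
F6 | step 23 | mixed isobutyl carbonic anhydride of F5 | CC[C@H](C)/C=C(C)/C=C/C1=CC2=C(Cl)C(=O)[C@@](C)(O[Si](C)(C)C(C)(C)C)[C@@H](C(=O)OC(=O)OCC(C)C)C2=CO1
F7 | step 23 | C8 diazoacetyl compound (diazomethyl ketone of F5) | CC[C@H](C)/C=C(C)/C=C/C1=CC2=C(Cl)C(=O)[C@@](C)(O[Si](C)(C)C(C)(C)C)[C@@H](C(=O)C=[N+]=[N-])C2=CO1
F8 | step 23 | (S)-4-ethoxy-4-oxobutan-2-yl ester of the homologated C8 acetic acid | CC[C@H](C)/C=C(C)/C=C/C1=CC2=C(Cl)C(=O)[C@@](C)(O[Si](C)(C)C(C)(C)C)[C@@H](CC(=O)O[C@@H](C)CC(=O)OCC)C2=CO1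
F9 | step 12 | tert-butyl 2-{4-[(3S)-3-acetoxy-2-oxobutylidene]-6-[dienyl]-4H-pyran-3-yl}acetate | CC[C@H](C)/C=C(C)/C=C/C1=C/C(=C/C(=O)[C@H](C)OC(C)=O)C(CC(=O)OC(C)(C)C)=CO1
F10 | step 12 | tert-butyl 2-{6-[dienyl]-4-[(3S)-3-hydroxy-2-oxobutylidene]-4H-pyran-3-yl}acetate | CC[C@H](C)/C=C(C)/C=C/C1=C/C(=C/C(=O)[C@H](C)O)C(CC(=O)OC(C)(C)C)=CO1
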